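**Retrosynthetic overview**

- The target is cut in one operation at three bonds around flavan C-8/O-7 (flavan numbering): the aryl ether C-8–O, the C-8–C(OH) bond and the O-7–CH(Ar) bond. This gives (R)-5,7-dihydroxy-4'-methoxyflavan and a racemic aurone spiro-epoxide, used as a masked 2-hydroxyaryl α-leaving-group 1,2-diketone.
- In the forward sense the dihydrofuran closes first (phenoxide opening of the epoxide, then para-aldol on the unveiled diketone). The chromanone closes second (oxidative dearomatising C–O coupling), in the same flask.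
- The aurone epoxide comes from the aurone, which comes from 4,6-dimethoxybenzofuran-3-one and anisaldehyde.
- The flavan pyran ring (first ring made) comes from Mitsunobu closure of an (S)-carbinol. The carbinol comes from asymmetric transfer hydrogenation of the ketone made from phloroglucinol and an aryl vinyl ketone.

Assumption: stereochemistry is taken exactly as the SMILES encodes it (flavan C-2 R; quaternary aryl-ether carbon S; carbinol carbon R; anisylic furan carbon S), and 2 and 7 are taken as catalogue chemicals.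

**Route**

Step 1
Reactants: 1 phloroglucinol (benzene-1,3,5-triol); 2 3-chloro-1-(4-methoxyphenyl)propan-1-one
Product: 4 1-(4-methoxyphenyl)-3-(2,4,6-trihydroxyphenyl)propan-1-one, via 1-(4-methoxyphenyl)prop-2-en-1-one 3 (not isolated)
Conditions: 1 (3 equiv), NaHCO3, H2O–MeCN, 40 °C
Reagents that add atoms: none
Why: bicarbonate eliminates HCl from 2 to the aryl vinyl ketone, and the phloroglucinol monoanion adds through carbon (Michael-type Friedel–Crafts alkylation), with excess 1 suppressing double alkylation; no stereocentre is formed.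

Step 2
Reactants: 4 1-(4-methoxyphenyl)-3-(2,4,6-trihydroxyphenyl)propan-1-one
Product: 5 2-[(3S)-3-hydroxy-3-(4-methoxyphenyl)propyl]benzene-1,3,5-triol
Conditions: RuCl[(S,S)-TsDPEN](p-cymene) (1 mol %), HCO2Na, H2O–MeOH, 40 °C
Reagents that add atoms: none
Why: Noyori asymmetric transfer hydrogenation of an aryl alkyl ketone, in which the (S,S) catalyst gives the (S)-carbinol as for acetophenone-type substrates, and free phenols are tolerated under the near-neutral formate conditions.

Step 3
Reactants: 5 2-[(3S)-3-hydroxy-3-(4-methoxyphenyl)propyl]benzene-1,3,5-triol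
Product: 6 (2R)-2-(4-methoxyphenyl)-3,4-dihydro-2H-chromene-5,7-diol
Conditions: PPh3, DIAD, THF, 0 °C
Reagents that add atoms: none
Why: intramolecular Mitsunobu etherification (6-exo-tet) by either of the two equivalent ortho phenols displaces the activated benzylic oxygen with inversion, so the (S)-carbinol gives C-2 (R).

Step 4
Reactants: 7 4,6-dimethoxy-1-benzofuran-3(2H)-one; 8 4-methoxybenzaldehyde
Product: 9 (2Z)-4,6-dimethoxy-2-(4-methoxybenzylidene)-1-benzofuran-3(2H)-one
Conditions: KOH (cat.), MeOH, 60 °C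
Reagents that add atoms: none
Why: aldol condensation (Knoevenagel type) of the active methylene with the aldehyde gives the thermodynamically preferred (Z)-aurone.

Step 5
Reactants: 9 (2Z)-4,6-dimethoxy-2-(4-methoxybenzylidene)-1-benzofuran-3(2H)-one
Product: 10 rac-(2R,3'R)-4,6-dimethoxy-3'-(4-methoxyphenyl)-3H-spiro[1-benzofuran-2,2'-oxiran]-3-one
Conditions: DMDO, acetone–CH2Cl2, 0 °C; used crude
Reagents that add atoms: dimethyldioxirane CC1(C)OO1
Why: neutral electrophilic (dioxirane) epoxidation of the enol-ether C=C, a known reaction of aurones, adds oxygen syn, and the racemate is sufficient because the spiro centre is destroyed and the anisylic centre equilibrates in step 6.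

Step 6
Reactants: 6 (2R)-2-(4-methoxyphenyl)-3,4-dihydro-2H-chromene-5,7-diol; 10 rac-(2R,3'R)-4,6-dimethoxy-3'-(4-methoxyphenyl)-3H-spiro[1-benzofuran-2,2'-oxiran]-3-one
Product: 13 CNP0251458.1 (target), via aryloxy-1,2-diketone 11 (not isolated), via furochromenol 12 (not isolated)
Conditions: Cs2CO3 (2.2 equiv), MeCN, 0 °C → rt; then PhI(OAc)2 (1.1 equiv), −20 → 0 °C, same flask; chromatography
Reagents that add atoms: none
Why: Proposed new method: the less hindered 7-phenoxide opens the doubly activated spiro-epoxide at the anisylic carbon (SN2) and the hemiketal alkoxide collapses to diketone 11; C-8 (para to the 5-phenoxide) then adds irreversibly to the central carbonyl to close the dihydrofuran 12 (closest known reaction: interrupted Feist–Bénary annulation), with aryl trans to aroyl because the anisylic centre epimerises through the enol and the less hindered transition state is taken; PhI(OAc)2 then oxidises the 5-phenoxide and the tethered aryl OH adds to C-8 in a necessarily cis-fused six-membered ring (closest known reaction: griseofulvin-type oxidative phenol C–O coupling); the new triad is therefore set in one relative sense, but its absolute sense is biased only weakly by C-2 (C–C bond formation anti to axial H-2 should favour 13), so the diastereomer with the mirror-image triad is removed by chromatography.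

**Compound list**

1 | phloroglucinol (benzene-1,3,5-triol) | Oc1cc(O)cc(O)c1 | starting material
2 | 3-chloro-1-(4-methoxyphenyl)propan-1-one | COc1ccc(cc1)C(=O)CCCl | starting material
3 | 1-(4-methoxyphenyl)prop-2-en-1-one | COc1ccc(cc1)C(=O)C=C | intermediate (not isolated)
4 | 1-(4-methoxyphenyl)-3-(2,4,6-trihydroxyphenyl)propan-1-one | COc1ccc(cc1)C(=O)CCc1c(O)cc(O)cc1O | intermediate
5 | 2-[(3S)-3-hydroxy-3-(4-methoxyphenyl)propyl]benzene-1,3,5-triol | COc1ccc(cc1)[C@@H](O)CCc1c(O)cc(O)cc1O | intermediate
6 | (2R)-2-(4-methoxyphenyl)-3,4-dihydro-2H-chromene-5,7-diol [(2R)-5,7-dihydroxy-4'-methoxyflavan] | COc1ccc(cc1)[C@H]1CCc2c(O)cc(O)cc2O1 | intermediate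
7 | 4,6-dimethoxy-1-benzofuran-3(2H)-one | COc1cc(OC)c2C(=O)COc2c1 | starting material
8 | 4-methoxybenzaldehyde | COc1ccc(C=O)cc1 | starting material
9 | (2Z)-4,6-dimethoxy-2-(4-methoxybenzylidene)-1-benzofuran-3(2H)-one | COc1ccc(cc1)/C=C2\Oc3cc(OC)cc(OC)c3C2=O | intermediate
10 | rac-(2R,3'R)-4,6-dimethoxy-3'-(4-methoxyphenyl)-3H-spiro[1-benzofuran-2,2'-oxiran]-3-one (racemate, one enantiomer drawn) | COc1ccc(cc1)[C@H]2O[C@@]23Oc4cc(OC)cc(OC)c4C3=O | intermediate
11 | (3RS)-1-(2-hydroxy-4,6-dimethoxyphenyl)-3-{[(2R)-5-hydroxy-2-(4-methoxyphenyl)-3,4-dihydro-2H-chromen-7-yl]oxy}-3-(4-methoxyphenyl)propane-1,2-dione (C-3 epimers, equilibrating) | COc1ccc(cc1)[C@H]1CCc2c(O)cc(OC(c3ccc(OC)cc3)C(=O)C(=O)c3c(O)cc(OC)cc3OC)cc2O1 | intermediate (not isolated)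
12 | [(2R,8S,9S)-5,9-dihydroxy-2,8-bis(4-methoxyphenyl)-3,4,8,9-tetrahydro-2H-furo[2,3-h]chromen-9-yl](2-hydroxy-4,6-dimethoxyphenyl)methanone | COc1ccc(cc1)[C@H]1CCc2c(O)cc3O[C@@H](c4ccc(OC)cc4)[C@](O)(C(=O)c4c(O)cc(OC)cc4OC)c3c2O1 | intermediate (not isolated)
13 | CNP0251458.1: compound 12 in which the 2-hydroxyl oxygen of the aroyl group is bonded to C-9a, giving the cis-fused 3-hydroxy-5,7-dimethoxychroman-4-one and the 5-oxo cross-conjugated dienone; 2R, 8S, 9R, 9aS in furo[2,3-h]chromene numbering | COc1ccc([C@H]2CCC3=C(O2)[C@]24Oc5cc(OC)cc(OC)c5C(=O)[C@@]2(O)[C@H](c2ccc(OC)cc2)OC4=CC3=O)cc1 | target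

**Step count and risks**

Total steps: 6. Longest linear sequence: 4 (steps 1, 2, 3, 6).

Most likely to fail, first: step 6. Three things can go wrong:
- alkylation at O-5, or aldol closure at C-6 instead of C-8;
- the weak 1,4-induction from C-2 leaves up to half of the material as the diastereomer with the mirror-image triad;
- the tertiary p-hydroxybenzylic alcohol 12 dehydrates to the benzofuran if the mixture turns acidic.

The fallback replaces the one-flask union by a stereochemical relay and sets out from 6. Commercial flavokawain A is O-allylated to (2E)-1-[2-(allyloxy)-4,6-dimethoxyphenyl]-3-(4-methoxyphenyl)prop-2-en-1-one F1. F1 is epoxidised under Juliá–Colonna conditions (poly-D-leucine, urea–H2O2, DBU) to [2-(allyloxy)-4,6-dimethoxyphenyl][(2S,3R)-3-(4-methoxyphenyl)oxiran-2-yl]methanone F2. The caesium 7-phenoxide of 6 opens F2 at the anisylic carbon with inversion to (2S,3S)-1-[2-(allyloxy)-4,6-dimethoxyphenyl]-2-hydroxy-3-{[(2R)-5-hydroxy-2-(4-methoxyphenyl)-3,4-dihydro-2H-chromen-7-yl]oxy}-3-(4-methoxyphenyl)propan-1-one F3, in which the anisylic centre is not enolisable. Buffered Dess–Martin oxidation (NaHCO3, CH2Cl2, 0 °C) gives the 1,2-diketone under non-basic conditions, and it is expected to close onto C-8 before it enolises. This gives [(2R,8S,9S)-5,9-dihydroxy-2,8-bis(4-methoxyphenyl)-3,4,8,9-tetrahydro-2H-furo[2,3-h]chromen-9-yl][2-(allyloxy)-4,6-dimethoxyphenyl]methanone F4. Pd(PPh3)4/morpholine removes the allyl group, and the route is rejoined at 12, which is oxidised with PhI(OAc)2 as in step 6.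

Second: step 3. The p-methoxybenzylic alkoxyphosphonium may ionise and erode the ee, and three free phenols are present. The fallback avoids substitution at that carbon and sets out from 4. Cyclodehydration (cat. TsOH, toluene, water removal) gives 2-(4-methoxyphenyl)-4H-chromene-5,7-diol F5. Asymmetric hydrogenation with a cationic Ir–phosphinooxazoline catalyst (Pfaltz-type hydrogenation of 4H-chromenes) then gives 6 directly, where the route is rejoined; steps 2 and 3 are skipped.

Third: step 1. Polyalkylation or O-alkylation of phloroglucinol, and polymerisation of the vinyl ketone, are the risks. The fallback builds the three-carbon link by olefination and sets out from 1. Vilsmeier–Haack formylation gives 2,4,6-trihydroxybenzaldehyde F6. Wittig reaction with commercial 1-(4-methoxyphenyl)-2-(triphenylphosphoranylidene)ethan-1-one gives (2E)-1-(4-methoxyphenyl)-3-(2,4,6-trihydroxyphenyl)prop-2-en-1-one F7. Hydrogenation of the C=C bond (H2, Pd/C, EtOAc, stopped after one equivalent) gives 4, where the route is rejoined.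

Further compounds

F1 | step 6 | (2E)-1-[2-(allyloxy)-4,6-dimethoxyphenyl]-3-(4-methoxyphenyl)prop-2-en-1-one | COc1ccc(/C=C/C(=O)c2c(OCC=C)cc(OC)cc2OC)cc1
F2 | step 6 | [2-(allyloxy)-4,6-dimethoxyphenyl][(2S,3R)-3-(4-methoxyphenyl)oxiran-2-yl]methanone | COc1ccc(cc1)[C@H]1O[C@@H]1C(=O)c1c(OCC=C)cc(OC)cc1OC
F3 | step 6 | (2S,3S)-1-[2-(allyloxy)-4,6-dimethoxyphenyl]-2-hydroxy-3-{[(2R)-5-hydroxy-2-(4-methoxyphenyl)-3,4-dihydro-2H-chromen-7-yl]oxy}-3-(4-methoxyphenyl)propan-1-one | COc1ccc(cc1)[C@H](Oc1cc(O)c2CC[C@@H](Oc2c1)c1ccc(OC)cc1)[C@H](O)C(=O)c1c(OCC=C)cc(OC)cc1OC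
F4 | step 6 | [(2R,8S,9S)-5,9-dihydroxy-2,8-bis(4-methoxyphenyl)-3,4,8,9-tetrahydro-2H-furo[2,3-h]chromen-9-yl][2-(allyloxy)-4,6-dimethoxyphenyl]methanone | COc1ccc(cc1)[C@H]1CCc2c(O)cc3O[C@@H](c4ccc(OC)cc4)[C@](O)(C(=O)c4c(OCC=C)cc(OC)cc4OC)c3c2O1
F5 | step 3 | 2-(4-methoxyphenyl)-4H-chromene-5,7-diol | COc1ccc(cc1)C1=CCc2c(O)cc(O)cc2O1
F6 | step 1 | 2,4,6-trihydroxybenzaldehyde | O=Cc1c(O)cc(O)cc1O
F7 | step 1 | (2E)-1-(4-methoxyphenyl)-3-(2,4,6-trihydroxyphenyl)prop-2-en-1-one | COc1ccc(cc1)C(=O)/C=C/c1c(O)cc(O)cc1O
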